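## Analysis of the target

The target is a tetracyclic depsidone. Two benzene rings (ring A and ring B) are joined by a diaryl ether oxygen and by an aryl ester, which together close the seven-membered ring C; ring B is also fused to a five-membered hydroxy-lactone (ring D). For the discussion the ring carbons are labelled as follows.

- Ring A: A1 carries the ring C carbonyl, A2 the ether oxygen, A3 the free OH, A4 the OMe, A5 is C–H, A6 carries CH3.
- Ring B: B1 carries the ether oxygen, B2 the ester oxygen, B3 a CH3, B4 the free OH, B5 the lactone carbonyl, B6 the hemiacetal carbon.

The only stereocentre is the hemiacetal carbon of ring D, with R configuration. It is a lactol in ring–chain equilibrium with the open formyl acid, so it is configurationally labile and no other stereogenic element in the molecule can control it. The sensitive groups are the aryl ester of ring C (opened by hydroxide, alkoxide or a neighbouring phenoxide), the lactol (opened by base, acetalised by alcohols under acid) and three free hydroxyl groups on electron-rich rings. The synthesis is hard for three reasons: ring B is hexasubstituted with six different neighbours in fixed order; the ether oxygen is flanked by four ortho substituents; and the aldehyde oxidation level at the B6 carbon sits beside two aryl methyl groups, which makes a late benzylic oxidation unattractive.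

The strategy rests on one feature of ring B. The B1 oxygen and the B4 oxygen are para, and B5 and B6 carry two adjacent carbon substituents at the acid and aldehyde oxidation levels. This is the pattern formed when a 2-oxygenated furan (C2 becomes B4, C5 becomes B1, the ring oxygen becomes the B1 oxygen, and the 3- and 4-substituents become B3–CH3 and B2–O) adds a two-carbon alkyne (B5, B6) and the oxygen bridge opens.

## Retrosynthetic reasoning

**20 to 19.** The hemiacetal centre cannot be carried through solution chemistry, so it is addressed last and physically. Racemic lactol 19 equilibrates through its open form, and the R enantiomer 20 is collected by a crystallisation that drains this equilibrium. No bond is cut; all covalent chemistry can therefore be planned for the racemate.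

**19 to 17.** Ring D is opened at the lactone C–O bond and the hemiacetal is traced back to a dimethyl acetal beside a methyl ester, with the A3 phenol masked as a methoxymethyl ether. One aqueous acid treatment should then hydrolyse the acetal to formyl ester 18, close the hydroxy-lactone with loss of methanol and free the A3 phenol. The aldehyde oxidation level at the B6 carbon is thus present from the start and never has to be made by C–H oxidation.

**17 to 15.** After removal of the silyl group at the B4 oxygen (16 from 17 in the backward sense), the ester bond of ring C between the A1 carboxyl and the B2 oxygen is cut to give hydroxy acid 15. The ester is cut before the ether because it is the more labile link and is best formed late. The forward step is an intramolecular seven-ring lactonisation in which the diaryl ether already holds acid and phenol in ortho positions. Only the B2 hydroxyl may be free at that stage, which is why A3 and B4 stay protected.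

**15 to 8 and 12.** Acid 15 comes from benzyl ether 14 by hydrogenolysis, and 14 from aldehyde 13 by chlorite oxidation. The A2–O bond of 13 is then cut, giving phenol 8 and fluoroaldehyde 12. The cut is made on the ring A side because ring B then only has to offer a free phenol at B1, and the formyl group of 12 serves twice: as the activating group for fluoride displacement and as the latent carboxyl of ring C.

**8 to 3 and 6 (key disconnection).** In ring B the bonds B1–B6 and B4–B5 are cut. This returns silyloxyfuran 3 (C5 becomes B1, C2 becomes B4) and ynoate 6 (acetal-bearing carbon becomes B6, ester-bearing carbon becomes B5). The forward reaction must form both C–C bonds with the ester next to the silyloxy carbon and must open the oxygen bridge so that the bridging oxygen ends up as the free B1 phenol. All six substituents of ring B are set in one operation from two small achiral pieces, and the three ring B oxygens emerge differentiated (free OH, benzyl ether, silyl ether).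

**3 to 1, and 6 to 4.** Furan 3 is the silyl dienol ether of benzyl tetronate 2, which comes from 3-methyltetronic acid 1 by O-benzylation. Ynoate 6 comes from acetylenic acetal 4 by C-acylation of its lithium acetylide 5. Both precursors are two or one steps from purchased materials, so the risk of the route sits in the cycloaddition.

**12 to 9.** The aryl methyl of 12 is cut back to bromide 11, the methoxymethyl ether to phenol 10, and the bromine to 9. Aldehyde 9 already has formyl, fluorine, hydroxyl and methoxyl in the required 1,2,3,4 order; its free hydroxyl directs bromination to the para position, which is the carbon that must carry the methyl group.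

## Alternatives that were turned down

**Alternative 1: oxidative spirolactonisation and acyloxy shift.**
- Disconnection: the bond between the ring C ester oxygen and B2, so that B2 is a plain C–H in the precursor, diaryl ether acid A2.
- Forward key step: the trivalent iodine oxidant PhI(OAc)2 dearomatises ring B at its B4 phenol, and the A1 carboxyl adds at B1 to give the spiro quinone monoketal lactone A3. BF3·OEt2 then moves the acyloxy group from B1 to B2 with rearomatisation, which enlarges the six-membered spirolactone to ring C and gives A1.
- For: ring B needs one oxygen fewer before the key step, and ring C is closed by rearrangement instead of lactonisation. The diaryl ether of A2 has a hydrogen ortho to the ether oxygen and is less crowded than ether 13; on that point this alternative is stronger.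
- Against: the B4 phenol is hydrogen-bonded to the lactone carbonyl and is less oxidisable than ring A, so the oxidation has to be steered by the acetate on ring A. The cationic shift can also move the aryloxy group or reopen the ketal. Most seriously, A1 is a phthalide: the B6 carbon is CH2 and must be oxidised to the lactol after the key step, by radical halogenation next to two aryl methyl groups, and the acetate must then be removed.
- Comparison: the chosen route accepts the crowded ether formation but carries the aldehyde level from 4 and needs no C–H oxidation and no extra deprotection.

**Alternative 2: photochemical Wolff benzannulation.**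
- Disconnection: four C–C bonds of ring B, with ring A already attached through the ether oxygen.
- Forward key step: irradiation of diazo ketoester A5 gives, by Wolff rearrangement, a vinylketene; this adds siloxyalkyne A6 in a [2+2] cycloaddition, and the cyclobutenone opens and recloses by a six-electron electrocyclisation to give phenol A4.
- For: this is the most convergent way to the hexasubstituted ring. It avoids the intermolecular crowded ether formation and delivers the B2 hydroxyl free, so no benzyl ether and no hydrogenolysis are needed; on those points it is stronger.
- Against: A5 is a β-aryloxy enone with an acetal and a diazo ketoester, a labile vinylogous ester that needs a long sequence (O-vinylation of a hindered ring A phenol, then diazo transfer). A6 must be made from an ynolate. The photochemical step has to work in the presence of benzyl and aryl ether chromophores, and migration of the wrong group in the Wolff step, or ketene dimerisation, would cost material late.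
- Comparison: the chosen route reaches both cycloaddition partners in one to two steps from purchased materials and runs its key step thermally on simple compounds, at the price of three protecting-group operations afterwards.

**Alternative 3: carbenoid O–H insertion from a quinone diazide.**
- Disconnection: the A2–O bond, cut inside a depside, so that the ether and ring C close together.
- Forward key step: Rh2(OAc)4 converts the ortho-quinone diazide ester A8 into a carbenoid at A2, which inserts into the O–H bond of the B1 phenol and tautomerises to A7.
- For: the crowded ether is made intramolecularly under neutral conditions and the A3 phenol appears unprotected; on both points it is stronger than an intermolecular fluoride displacement.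
- Against: A8 needs an ortho-aminophenol on ring A (nitration, reduction, diazotisation) and a depside ester placed selectively on one of two adjacent ring B oxygens, where acyl migration can scramble the regiochemistry. Ortho-quinone diazides are prone to ring contraction by Wolff rearrangement, and the carbenoid can attack the benzyl ether or the aryl methyl groups. A7 is again a phthalide that needs late benzylic oxidation, now also beside a benzyl ether, and debenzylation.
- Comparison: the chosen route forms the ether by a polar step whose regiochemistry cannot scramble, because only one ring B oxygen is free, and ends at the correct oxidation level.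

Key step: step 4

Assumption: the hemiacetal carbon of ring D epimerises in solution through the ring-opened formyl acid, so the R configuration of 20 is taken as that of the crystalline solid, and racemic 19 is taken to crystallise as a conglomerate.

## Route

**Step 1**
Reactants: 1 3-methyltetronic acid (4-hydroxy-3-methylfuran-2(5H)-one)
Product: 2 4-(benzyloxy)-3-methylfuran-2(5H)-one
Conditions: BnOH, PPh3, DIAD, THF, 0 °C to rt
Reagents that add atoms: benzyl alcohol, OCc1ccccc1
Why: Mitsunobu O-alkylation of the acidic vinylogous acid should give the 4-O-benzyl tetronate with oxygen selectivity and avoid the C3 benzylation that basic alkylation risks.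

**Step 2**
Reactants: 2 4-(benzyloxy)-3-methylfuran-2(5H)-one
Product: 3 4-(benzyloxy)-3-methyl-2-[(triisopropylsilyl)oxy]furan
Conditions: TIPSOTf, Et3N, CH2Cl2, 0 °C to rt; filtration through basic alumina under N2, used directly
Reagents that add atoms: triisopropylsilyl trifluoromethanesulfonate, CC(C)[Si](OS(=O)(=O)C(F)(F)F)(C(C)C)C(C)C
Why: Soft enolisation (silyl triflate on the lactone carbonyl, amine removes a C5 proton) is the standard way from butenolides and tetronates to 2-silyloxyfurans and is driven by aromatisation; the triisopropylsilyl group is chosen for resistance to protodesilylation.

**Step 3**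
Reactants: 4 3,3-dimethoxyprop-1-yne
Product: 6 methyl 4,4-dimethoxybut-2-ynoate, via lithium 3,3-dimethoxyprop-1-yn-1-ide 5 (not isolated)
Conditions: n-BuLi, THF, −78 °C; ClCO2Me, −78 to 0 °C
Reagents that add atoms: methyl chloroformate, COC(=O)Cl
Why: Deprotonation of the terminal alkyne and C-acylation of the lithium acetylide with a chloroformate is a standard ynoate synthesis, and the acetal is inert to the base.

**Step 4**
Reactants: 3 4-(benzyloxy)-3-methyl-2-[(triisopropylsilyl)oxy]furan (1.3 equiv); 6 methyl 4,4-dimethoxybut-2-ynoate
Product: 8 methyl 4-(benzyloxy)-2-(dimethoxymethyl)-3-hydroxy-5-methyl-6-[(triisopropylsilyl)oxy]benzoate, via oxanorbornadiene cycloadduct 7 (not isolated)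
Conditions: toluene, 90 °C, sealed tube, N2; chromatography on Et3N-deactivated silica
Reagents that add atoms: none
Why: This is a polarised, asynchronous [4+2] cycloaddition: furan C5, the only unsubstituted diene terminus and the carbon made nucleophilic by both the 2-silyloxy group (vinylogously) and the 4-benzyloxy group (as enol ether β-carbon), bonds first to the alkyne carbon β to the ester, and furan C2 then bonds to the ester-bearing carbon to give oxanorbornadiene 7. In 7 the C–O bond at the silyloxy-bearing bridgehead ionises, because only there is the cation stabilised by an attached oxygen, and loss of the proton from the other bridgehead aromatises the ring, so the bridging oxygen ends as the free B1 phenol para to the silyl ether. The closest known reaction type is the Diels–Alder reaction of 2-silyloxyfurans with acetylenic esters, which opens in the same way to 4-silyloxyphenols. Ring B is closed by intermolecular suprafacial cycloaddition (bonds B1–B6 and B4–B5) followed by opening of the oxygen bridge; the two bridgehead stereocentres of 7 vanish on aromatisation and no stereocentre is set. The step needs one regiochemistry, ester next to the silyloxy carbon and acetal next to the new phenol, and the matched polarisation of the donor-activated C5 and the β-carbon of the ynoate secures it. The bulky triisopropylsilyl group should hold back silyl transfer and protodesilylation of 3 by the phenolic product, and the neutral thermal conditions spare the acetal.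

**Step 5**
Reactants: 9 2-fluoro-3-hydroxy-4-methoxybenzaldehyde
Product: 10 6-bromo-2-fluoro-3-hydroxy-4-methoxybenzaldehyde
Conditions: NBS, MeCN, 0 °C to rt
Reagents that add atoms: N-bromosuccinimide, O=C1CCC(=O)N1Br
Why: In this electrophilic aromatic bromination the free hydroxyl is the strongest director and both its ortho positions are occupied (F and OMe), so substitution should go para to it, at the carbon ortho to the formyl group that must later carry the methyl.

**Step 6**
Reactants: 10 6-bromo-2-fluoro-3-hydroxy-4-methoxybenzaldehyde
Product: 11 6-bromo-2-fluoro-4-methoxy-3-(methoxymethoxy)benzaldehyde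
Conditions: MOMCl, i-Pr2NEt, CH2Cl2, 0 °C to rt
Reagents that add atoms: chloromethyl methyl ether, COCCl
Why: O-Alkylation of the phenol gives the methoxymethyl ether, which should survive carbonate, chlorite, hydrogenation, carbodiimide and buffered fluoride and leave in the final acid step together with the acetal.

**Step 7**
Reactants: 11 6-bromo-2-fluoro-4-methoxy-3-(methoxymethoxy)benzaldehyde
Product: 12 2-fluoro-4-methoxy-3-(methoxymethoxy)-6-methylbenzaldehyde
Conditions: trimethylboroxine, Pd(PPh3)4 (5 mol %), K2CO3, 1,4-dioxane, 100 °C
Reagents that add atoms: trimethylboroxine, CB1OB(C)OB(C)O1
Why: Suzuki–Miyaura methylation; zerovalent palladium inserts into the C–Br bond activated by the ortho formyl group and leaves the C–F bond alone, and the anhydrous carbonate avoids hydrolysis of the activated fluoride.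

**Step 8**
Reactants: 8 methyl 4-(benzyloxy)-2-(dimethoxymethyl)-3-hydroxy-5-methyl-6-[(triisopropylsilyl)oxy]benzoate; 12 2-fluoro-4-methoxy-3-(methoxymethoxy)-6-methylbenzaldehyde
Product: 13 methyl 4-(benzyloxy)-2-(dimethoxymethyl)-3-[2-formyl-5-methoxy-6-(methoxymethoxy)-3-methylphenoxy]-5-methyl-6-[(triisopropylsilyl)oxy]benzoate
Conditions: Cs2CO3, DMSO (anhydrous), 90 °C
Reagents that add atoms: none
Why: Nucleophilic aromatic substitution by addition–elimination: the caesium phenoxide of 8, the only acidic site, adds at the fluorine-bearing carbon of 12, the ortho formyl group stabilises the Meisenheimer adduct, and fluoride is the best leaving group for a rate-limiting addition. Ester, acetal, benzyl ether and the hindered aryl silyl ether should tolerate anhydrous carbonate.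

**Step 9**
Reactants: 13 diaryl ether aldehyde (named in step 8)
Product: 14 2-[2-(benzyloxy)-6-(dimethoxymethyl)-5-(methoxycarbonyl)-3-methyl-4-[(triisopropylsilyl)oxy]phenoxy]-4-methoxy-3-(methoxymethoxy)-6-methylbenzoic acid
Conditions: NaClO2, NaH2PO4, 2-methyl-2-butene, t-BuOH/THF/H2O, rt
Reagents that add atoms: sodium chlorite, [Na+].[O-]Cl=O
Why: Pinnick oxidation converts the hindered aryl aldehyde into the acid at about pH 4, where the acetal, the methoxymethyl ether and the silyl ether persist; the alkene scavenger removes hypochlorous acid before it can chlorinate the single free position of ring A.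

**Step 10**
Reactants: 14 benzyl ether acid (named in step 9)
Product: 15 2-[6-(dimethoxymethyl)-2-hydroxy-5-(methoxycarbonyl)-3-methyl-4-[(triisopropylsilyl)oxy]phenoxy]-4-methoxy-3-(methoxymethoxy)-6-methylbenzoic acid
Conditions: H2 (1 atm), 10% Pd/C, EtOAc, rt
Reagents that add atoms: none
Why: Hydrogenolysis cleaves only the benzyl aryl ether and so frees the B2 hydroxyl; the diaryl ether, silyl ether, methoxymethyl ether and dimethyl acetal are stable in neutral ethyl acetate.

**Step 11**
Reactants: 15 hydroxy acid (named in step 10)
Product: 16 methyl 6-(dimethoxymethyl)-3-methoxy-4-(methoxymethoxy)-1,9-dimethyl-11-oxo-8-[(triisopropylsilyl)oxy]-11H-dibenzo[b,e][1,4]dioxepine-7-carboxylate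
Conditions: DCC, DMAP (cat.), CH2Cl2 (0.005 M), rt
Reagents that add atoms: none
Why: Carbodiimide lactonisation with acyl transfer by DMAP (Steglich type) closes the seven-membered ring C; the diaryl ether holds acid and phenol ortho to each other, the B2 hydroxyl is the only free hydroxyl, and high dilution disfavours intermolecular esters.

**Step 12**
Reactants: 16 protected depsidone (named in step 11)
Product: 17 methyl 6-(dimethoxymethyl)-8-hydroxy-3-methoxy-4-(methoxymethoxy)-1,9-dimethyl-11-oxo-11H-dibenzo[b,e][1,4]dioxepine-7-carboxylate
Conditions: Bu4NF, AcOH (1:1), THF, 0 °C
Reagents that add atoms: none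
Why: Fluoride cleaves the aryl silyl ether; the acetic acid buffer keeps the released B4 phenoxide protonated so that the aryl ester of ring C is not transesterified.

**Step 13**
Reactants: 17 phenol depsidone (named in step 12)
Product: 19 racemic hydroxy-lactone depsidone (constitution of the target as the racemate), via formyl ester 18 (not isolated)
Conditions: 3 M aq. HCl, THF, 50 °C
Reagents that add atoms: water, O
Why: Acid hydrolysis of the dimethyl acetal and of the methoxymethyl ether gives formyl ester 18, whose aldehyde hydrate attacks the neighbouring methyl ester in a 5-exo-trig lactonisation (as γ-hydroxy esters lactonise) and expels methanol to give the hydroxy-lactone. The hindered aryl ester of ring C should survive these conditions. The new hemiacetal centre forms without control and equilibrates, so 19 is racemic.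

**Step 14**
Reactants: 19 racemic hydroxy-lactone depsidone
Product: 20 target, the R enantiomer of the hydroxy-lactone depsidone (ring A: A3–OH, A4–OMe, A6–CH3; ring B: B3–CH3, B4–OH; ring D hemiacetal carbon R)
Conditions: seed crystals of 20, AcOH (cat.), MeCN, glass beads, vigorous stirring, 25 °C; filtration, cold wash
Reagents that add atoms: none
Why: Proposed new method: in the slurry the dissolved enantiomers interconvert through the ring-opened formyl acid (ring–chain tautomerism, catalysed by acetic acid), while grinding and seeding let crystals of the R form grow at the expense of the S form until the solid is of one handedness. The closest known reaction types are attrition-enhanced deracemisation of racemising conglomerates and the crystallisation-driven enrichment of one anomer of a mutarotating sugar, which also acts at a hemiacetal carbon. The stereocentre is set by the handedness of the seed crystals.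

## Compound list

1 | 3-methyltetronic acid (4-hydroxy-3-methylfuran-2(5H)-one) | CC1=C(O)COC1=O | starting material
2 | 4-(benzyloxy)-3-methylfuran-2(5H)-one | CC1=C(OCc2ccccc2)COC1=O | intermediate
3 | 4-(benzyloxy)-3-methyl-2-[(triisopropylsilyl)oxy]furan | Cc1c(O[Si](C(C)C)(C(C)C)C(C)C)occ1OCc1ccccc1 | intermediate
4 | 3,3-dimethoxyprop-1-yne | C#CC(OC)OC | starting material
5 | lithium 3,3-dimethoxyprop-1-yn-1-ide | [Li]C#CC(OC)OC | intermediate (not isolated)
6 | methyl 4,4-dimethoxybut-2-ynoate | COC(=O)C#CC(OC)OC | intermediate
7 | methyl 5-(benzyloxy)-3-(dimethoxymethyl)-6-methyl-1-[(triisopropylsilyl)oxy]-7-oxabicyclo[2.2.1]hepta-2,5-diene-2-carboxylate (racemic) | COC(=O)C1=C(C(OC)OC)C2OC1(O[Si](C(C)C)(C(C)C)C(C)C)C(C)=C2OCc1ccccc1 | intermediate (not isolated)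
8 | methyl 4-(benzyloxy)-2-(dimethoxymethyl)-3-hydroxy-5-methyl-6-[(triisopropylsilyl)oxy]benzoate | COC(=O)c1c(O[Si](C(C)C)(C(C)C)C(C)C)c(C)c(OCc2ccccc2)c(O)c1C(OC)OC | intermediate
9 | 2-fluoro-3-hydroxy-4-methoxybenzaldehyde | COc1ccc(C=O)c(F)c1O | starting material
10 | 6-bromo-2-fluoro-3-hydroxy-4-methoxybenzaldehyde | COc1cc(Br)c(C=O)c(F)c1O | intermediate
11 | 6-bromo-2-fluoro-4-methoxy-3-(methoxymethoxy)benzaldehyde | COCOc1c(OC)cc(Br)c(C=O)c1F | intermediate
12 | 2-fluoro-4-methoxy-3-(methoxymethoxy)-6-methylbenzaldehyde | COCOc1c(OC)cc(C)c(C=O)c1F | intermediate
13 | methyl 4-(benzyloxy)-2-(dimethoxymethyl)-3-[2-formyl-5-methoxy-6-(methoxymethoxy)-3-methylphenoxy]-5-methyl-6-[(triisopropylsilyl)oxy]benzoate | COC(=O)c1c(O[Si](C(C)C)(C(C)C)C(C)C)c(C)c(OCc2ccccc2)c(Oc2c(C=O)c(C)cc(OC)c2OCOC)c1C(OC)OC | intermediate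
14 | 2-[2-(benzyloxy)-6-(dimethoxymethyl)-5-(methoxycarbonyl)-3-methyl-4-[(triisopropylsilyl)oxy]phenoxy]-4-methoxy-3-(methoxymethoxy)-6-methylbenzoic acid | COC(=O)c1c(O[Si](C(C)C)(C(C)C)C(C)C)c(C)c(OCc2ccccc2)c(Oc2c(C(=O)O)c(C)cc(OC)c2OCOC)c1C(OC)OC | intermediate
15 | 2-[6-(dimethoxymethyl)-2-hydroxy-5-(methoxycarbonyl)-3-methyl-4-[(triisopropylsilyl)oxy]phenoxy]-4-methoxy-3-(methoxymethoxy)-6-methylbenzoic acid | COC(=O)c1c(O[Si](C(C)C)(C(C)C)C(C)C)c(C)c(O)c(Oc2c(C(=O)O)c(C)cc(OC)c2OCOC)c1C(OC)OC | intermediate
16 | methyl 6-(dimethoxymethyl)-3-methoxy-4-(methoxymethoxy)-1,9-dimethyl-11-oxo-8-[(triisopropylsilyl)oxy]-11H-dibenzo[b,e][1,4]dioxepine-7-carboxylate | COC(=O)c1c(O[Si](C(C)C)(C(C)C)C(C)C)c(C)c2OC(=O)c3c(C)cc(OC)c(OCOC)c3Oc2c1C(OC)OC | intermediate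
17 | methyl 6-(dimethoxymethyl)-8-hydroxy-3-methoxy-4-(methoxymethoxy)-1,9-dimethyl-11-oxo-11H-dibenzo[b,e][1,4]dioxepine-7-carboxylate | COC(=O)c1c(O)c(C)c2OC(=O)c3c(C)cc(OC)c(OCOC)c3Oc2c1C(OC)OC | intermediate
18 | methyl 6-formyl-4,8-dihydroxy-3-methoxy-1,9-dimethyl-11-oxo-11H-dibenzo[b,e][1,4]dioxepine-7-carboxylate | COC(=O)c1c(O)c(C)c2OC(=O)c3c(C)cc(OC)c(O)c3Oc2c1C=O | intermediate (not isolated)
19 | racemic hydroxy-lactone depsidone (target constitution, both configurations at the hemiacetal carbon of ring D) | COc1cc(C)c2c(c1O)Oc1c(c(C)c(O)c3c1C(O)OC3=O)OC2=O | intermediate
20 | target: hydroxy-lactone depsidone with R configuration at the hemiacetal carbon of ring D | COc1cc(C)c2c(c1O)Oc1c(c(C)c(O)c3c1[C@H](O)OC3=O)OC2=O | target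

## Step count and least certain steps

Total: 14 steps. Longest linear sequence: 10 steps (steps 1, 2, 4, 8, 9, 10, 11, 12, 13, 14); the ring A branch (steps 5, 6, 7, then 8 to 14) is equally long.

**Step 14 (proposed new method).** The racemate may crystallise as a racemic compound instead of a conglomerate, so that grinding and seeding give no enrichment. Interconversion in the mother liquor may also be too slow to feed the growing crystals, or fast enough to erode the solid during washing. The first seeds would have to come from a few milligrams separated on a chiral stationary phase at low temperature.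

The fallback uses a covalent auxiliary and known reactions. It sets out from 19, which is heated with (S)-1-phenylethanol and catalytic pyridinium tosylate in toluene over 4 Å molecular sieves. This is the acid-catalysed pseudo-ester formation typical of hydroxy-lactones; it leaves the phenols untouched and gives two acetal epimers that are configurationally stable without acid. The epimer with R configuration at the ring D carbon, the (S)-1-phenylethyl acetal F1, is separated by crystallisation or chromatography, and the other epimer is re-equilibrated with acid and recycled. Hydrogenolysis of the benzylic C–O bond of the auxiliary (H2, Pd/C, EtOAc, 0 °C, stopped at full conversion to avoid reduction of the lactol) breaks no bond at the stereocentre and returns to the route at 20, which is crystallised directly from the cold filtrate.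

**Step 4 (key step).** The cycloaddition joins a trisubstituted diene to a disubstituted ynoate. It may be slow enough that protodesilylation of 3 by the phenolic product, or conjugate addition at C5 without ring closure, outruns it. The acetal ortho to the new phenol may also ionise during purification.

The fallback introduces the acetal carbon after the cycloaddition. It sets out from 3, which is heated with methyl propiolate in toluene at 60 °C. This terminal ynoate is a far more reactive dienophile with the same polarisation, and after bridge opening should give methyl 4-(benzyloxy)-5-hydroxy-3-methyl-2-[(triisopropylsilyl)oxy]benzoate F2, whose single ring hydrogen is ortho to the free phenol. Magnesium-mediated ortho-formylation (MgCl2, Et3N, paraformaldehyde, MeCN, reflux) can only occur there and gives methyl 4-(benzyloxy)-2-formyl-3-hydroxy-5-methyl-6-[(triisopropylsilyl)oxy]benzoate F3. Acetalisation with trimethyl orthoformate and catalytic pyridinium tosylate in methanol returns to the route at 8.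

**Step 8.** The ether carries four ortho substituents and the fluoride has a donor oxygen beside it, so addition to 12 may be slow. Prolonged heating with carbonate can then cleave the silyl ether, which opens a second phenoxide to arylation, or degrade the aldehyde.

The fallback replaces addition–elimination by a copper-mediated Ullmann ether synthesis, the kind of coupling by which crowded diaryl ethers are usually made. It sets out from 8 and a bromide partner built by the logic of steps 5 to 7. Purchased 2-bromo-3-hydroxy-4-methoxybenzaldehyde F4 is iodinated para to the hydroxyl (N-iodosuccinimide, MeCN) to 2-bromo-3-hydroxy-6-iodo-4-methoxybenzaldehyde F5. This is protected (MOMCl, i-Pr2NEt) as 2-bromo-6-iodo-4-methoxy-3-(methoxymethoxy)benzaldehyde F6, then methylated selectively at the C–I bond (trimethylboroxine, Pd(PPh3)4, K2CO3, 80 °C) to 2-bromo-4-methoxy-3-(methoxymethoxy)-6-methylbenzaldehyde F7. Coupling of 8 with F7 (CuI, picolinic acid, K3PO4, DMSO, 90 °C), helped by the ortho formyl group, returns to the route at 13.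

**Step 13.** Ring closure may stall at formyl ester 18 or its cyclic methyl pseudo-ester because loss of methanol is incomplete. Forcing it with stronger acid or heat would begin to hydrolyse the aryl ester of ring C.

The fallback separates unmasking from ester cleavage. It sets out from 17, which is treated with 1 M aq. HCl in THF at rt only until the acetal and methoxymethyl ether are gone, and 18 is isolated. The methyl ester is then cleaved at its O–CH3 bond by nucleophilic dealkylation (LiI, EtOAc, reflux), which touches neither an aryl ester nor an aryl methyl ether. On acidification the carboxylic acid closes onto the neighbouring aldehyde, returning to the route at 19. No new compound is needed.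

## Further compounds

F1 | step 14 | (S)-1-phenylethyl acetal of the target lactol, R at the ring D acetal carbon | COc1cc(C)c2c(c1O)Oc1c(c(C)c(O)c3c1[C@H](O[C@@H](C)c4ccccc4)OC3=O)OC2=O
F2 | step 4 | methyl 4-(benzyloxy)-5-hydroxy-3-methyl-2-[(triisopropylsilyl)oxy]benzoate | COC(=O)c1cc(O)c(OCc2ccccc2)c(C)c1O[Si](C(C)C)(C(C)C)C(C)C
F3 | step 4 | methyl 4-(benzyloxy)-2-formyl-3-hydroxy-5-methyl-6-[(triisopropylsilyl)oxy]benzoate | COC(=O)c1c(C=O)c(O)c(OCc2ccccc2)c(C)c1O[Si](C(C)C)(C(C)C)C(C)C
F4 | step 8 | 2-bromo-3-hydroxy-4-methoxybenzaldehyde (purchased) | COc1ccc(C=O)c(Br)c1O
F5 | step 8 | 2-bromo-3-hydroxy-6-iodo-4-methoxybenzaldehyde | COc1cc(I)c(C=O)c(Br)c1O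
F6 | step 8 | 2-bromo-6-iodo-4-methoxy-3-(methoxymethoxy)benzaldehyde | COCOc1c(OC)cc(I)c(C=O)c1Br
F7 | step 8 | 2-bromo-4-methoxy-3-(methoxymethoxy)-6-methylbenzaldehyde | COCOc1c(OC)cc(C)c(C=O)c1Br
F0 | step 13 | none | none
A1 | alternative 1 | acetyl-protected phthalide depsidone | COc1cc(C)c2c(c1OC(C)=O)Oc1c(c(C)c(O)c3c1COC3=O)OC2=O
A2 | alternative 1 | diaryl ether acid with acetylated ring A and phthalide phenol ring B | COc1cc(C)c(C(=O)O)c(c1OC(C)=O)Oc1cc(C)c(O)c2c1COC2=O
A3 | alternative 1 | spiro quinone monoketal lactone | COc1cc(C)c2c(c1OC(C)=O)OC1(OC2=O)C=C(C)C(=O)C2=C1COC2=O
A4 | alternative 2 | diaryl ether with complete ring B (free phenol, silyl ether, ester, acetal) | COc1cc(C)c(C(=O)OC(C)(C)C)c(Oc2c(O)c(C)c(O[Si](C(C)C)(C(C)C)C(C)C)c(C(=O)OC)c2C(OC)OC)c1OCc1ccccc1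
A5 | alternative 2 | diazo ketoester carrying ring A as an enol aryl ether | COC(=O)C(=[N+]=[N-])C(=O)C(C(OC)OC)=COc1c(C(=O)OC(C)(C)C)c(C)cc(OC)c1OCc1ccccc1
A6 | alternative 2 | 1-[(triisopropylsilyl)oxy]prop-1-yne | CC#CO[Si](C(C)C)(C(C)C)C(C)C
A7 | alternative 3 | phthalide depsidone with free ring A phenol and benzyl ether on ring B | COc1cc(C)c2c(c1O)Oc1c(c(C)c(OCc4ccccc4)c3c1COC3=O)OC2=O
A8 | alternative 3 | ortho-quinone diazide ester of the ring B phthalide phenol | COC1=CC(C)=C(C(=O)Oc2c(C)c(OCc3ccccc3)c3C(=O)OCc3c2O)C(=[N+]=[N-])C1=O
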